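**Strategy.** Azulene numbering: C1 angelate, C3 carbinol, C4 anisoate, C6=C7 alkene, C8a methyl. The seven-membered ring carries oxygen on C4 and methyl on C6 between C3a and C7, the pattern of a 3-oxidopyrylium made from a 4-methylfuran. The route therefore forms C3a–C8a and C7–C8 in one intramolecular [5+2] cycloaddition of that ylide with the isopropenyl group C8a=C8, which closes the five- and the seven-membered ring at once and sets the quaternary C8a with its methyl trans to the ether bridge on C3a. The precursor is a monocyclic pyranone hemiacetal whose side chain holds C3 and C1. SmI2 then expels the bridging ether oxygen from C7 and C3a, leaving the C6=C7 alkene and H-3a.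

Key step: step 10

Remark on the chemistry: azulene numbering is used throughout and β means the face of the C8a methyl group (the C1 ester oxygen and the C3 hydroxyl are β; H-3a, the C4 ester oxygen and the isopropyl group are α).

Step 1
Reactants: 1 (2R)-2-hydroxy-3-methylbutanoic acid; 2 2,2-dimethylpropanal (pivalaldehyde)
Product: 3 (2R,5R)-2-tert-butyl-5-(propan-2-yl)-1,3-dioxolan-4-one (cis)
Conditions: p-TsOH (cat.), H2SO4 (cat.), pentane, reflux, Dean–Stark trap; recrystallisation
Reagents that add atoms: none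
Why: Acid-catalysed acetalisation with azeotropic removal of water (Seebach dioxolanone formation) gives the cis acetal as the thermodynamically favoured and crystallisable isomer, so the acetal centre is set by the existing centre.

Step 2
Reactants: 3 cis-dioxolanone; 4 1-bromo-3-methylbut-2-ene (prenyl bromide)
Product: 6 (2R,5R)-2-tert-butyl-5-(3-methylbut-2-en-1-yl)-5-(propan-2-yl)-1,3-dioxolan-4-one, via lithium enolate 5 (not isolated)
Conditions: LDA (lithium diisopropylamide), THF, −78 °C; then 4, DMPU, −78 → −30 °C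
Reagents that add atoms: none
Why: Self-regeneration of stereocentres (Seebach alkylation): the planar lithium enolate is alkylated by the reactive allylic bromide on the face opposite to the tert-butyl group, which creates the quaternary carbinol carbon, C3 of the target, with overall retention.

Step 3
Reactants: 6 prenyl dioxolanone
Product: 7 (2R,5R)-2-tert-butyl-5-{[(2R)-3,3-dimethyloxiran-2-yl]methyl}-5-(propan-2-yl)-1,3-dioxolan-4-one
Conditions: Shi ketone from D-fructose (0.3 equiv), Oxone (2KHSO5·KHSO4·K2SO4), K2CO3, Bu4NHSO4, MeCN/CH2(OMe)2/aq. Na2B4O7 buffer, 0 °C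
Reagents that add atoms: potassium peroxymonosulfate (active part of Oxone), [K+].[O-]S(=O)(=O)OO
Why: Shi epoxidation: the chiral dioxirane generated from the ketone and Oxone transfers oxygen to the electron-rich trisubstituted alkene under catalyst control (spiro transition state) and should set the R-configured secondary C–O centre that becomes C1, the remote quaternary centre having no say.

Step 4
Reactants: 7 epoxide
Product: 9 (3R,5R)-3-hydroxy-3-(propan-2-yl)-5-(prop-1-en-2-yl)oxolan-2-one, via allylic alcohol 8 (not isolated)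
Conditions: preformed Et2Al(TMP) (diethylaluminium 2,2,6,6-tetramethylpiperidide), PhMe, 0 °C → rt; aq. KNaC4H4O6; p-TsOH (cat.), CH2Cl2, rt
Reagents that add atoms: none
Why: Aluminium amide-mediated isomerisation of a trisubstituted epoxide to an allylic alcohol: the amide removes a proton from a methyl group of the gem-dimethyl carbon syn to the aluminium-bound oxygen, the C1–O bond is not touched (retention), and the secondary alkoxide then transacylates onto the activated dioxolanone carbonyl to close the five-membered lactone with loss of pivalaldehyde.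

Step 5
Reactants: 9 hydroxy lactone
Product: 10 (3R,5R)-3-(propan-2-yl)-5-(prop-1-en-2-yl)-3-(triethylsilyloxy)oxolan-2-one
Conditions: Et3SiOTf, 2,6-lutidine, CH2Cl2, −78 → 0 °C
Reagents that add atoms: triethylsilyl trifluoromethanesulfonate, CC[Si](CC)(CC)OS(=O)(=O)C(F)(F)F
Why: Silyl triflate silylation caps even a hindered tertiary alcohol, and the ether is needed so that the hydroxyl cannot add to the later pyrylium ylide.

Step 6
Reactants: 10 silylated lactone; 11 3-methylfuran
Product: 13 (2R,4R)-4-hydroxy-5-methyl-1-(4-methylfuran-2-yl)-2-(propan-2-yl)-2-(triethylsilyloxy)hex-5-en-1-one, via (4-methylfuran-2-yl)lithium 12 (not isolated)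
Conditions: 11, LiTMP (lithium 2,2,6,6-tetramethylpiperidide), THF, −78 → 0 °C; then 10, −78 → −20 °C; aq. NH4Cl
Reagents that add atoms: none
Why: Deprotonation of the furan by the hindered amide base should occur at the α-position remote from the methyl group (steric control, as with 3-methylthiophene), and nucleophilic acyl addition of the furyllithium to the non-enolisable lactone stops at the lithium lactolate, which opens on work-up to the furyl ketone and frees the C1 hydroxyl.

Step 7
Reactants: 13 hydroxy ketone; 14 (2Z)-2-methylbut-2-enoic acid (angelic acid)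
Product: 16 (3R,5R)-2,6-dimethyl-5-(4-methylfuran-2-carbonyl)-5-(triethylsilyloxy)hept-1-en-3-yl (2Z)-2-methylbut-2-enoate, via mixed anhydride 15 (not isolated)
Conditions: 14, 2,4,6-trichlorobenzoyl chloride, Et3N, PhMe, rt; then 13, 75 °C
Reagents that add atoms: none
Why: Yamaguchi esterification through the mixed anhydride acylates the secondary allylic alcohol at the less hindered angeloyl carbonyl and, run without DMAP, is known to keep the Z geometry of angelates.

Step 8
Reactants: 16 angelate ketone
Product: 17 (3R,5R)-5-[hydroxy(4-methylfuran-2-yl)methyl]-2,6-dimethyl-5-(triethylsilyloxy)hept-1-en-3-yl (2Z)-2-methylbut-2-enoate (both carbinol epimers)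
Conditions: NaBH4, MeOH/THF, 0 °C → rt
Reagents that add atoms: none
Why: Borohydride reduction of the non-enolisable heteroaryl ketone is chemoselective over the enoate, and the configuration of the new carbinol carbon does not matter because this carbon becomes trigonal in the ylide of step 10.

Step 9
Reactants: 17 furfuryl alcohol
Product: 18 (3R,5R)-5-(6-hydroxy-5-methyl-3-oxo-3,6-dihydro-2H-pyran-2-yl)-2,6-dimethyl-5-(triethylsilyloxy)hept-1-en-3-yl (2Z)-2-methylbut-2-enoate (epimers at the two ring sp3 carbons)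
Conditions: NBS, NaHCO3, NaOAc, THF/H2O (4:1), 0 °C
Reagents that add atoms: water, O
Why: Achmatowicz rearrangement: the electron-rich furan reacts with the bromonium source faster than the enoate or the inductively deactivated isopropenyl group, and the hydrated enedione closes through the furfuryl hydroxyl to the pyranone hemiacetal.

Step 10
Reactants: 18 pyranone hemiacetal
Product: 21 tricyclic 3a,7-epoxy enone (cycloadduct), via mesylate 19 (not isolated), via oxidopyrylium ylide 20 (not isolated)
Conditions: MsCl, i-Pr2NEt, MeCN (0.01 M), 0 °C → 80 °C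
Reagents that add atoms: none
Why: Mesylation of the hemiacetal and base-induced loss of methanesulfonate give the 3-oxidopyrylium ylide 20, whose termini C3a and C7 add suprafacially across the tethered isopropenyl group in a concerted six-electron [5+2] cycloaddition that forms C3a–C8a and C7–C8. The closest known reaction type is the intramolecular oxidopyrylium–alkene cycloaddition of pyranones obtained by the Achmatowicz rearrangement. The cyclopentane closes through the C3a–C8a bond with the three-carbon tether exo, and the cycloheptenone closes through both new bonds as the carbocyclic perimeter of an 8-oxabicyclo[3.2.1]octenone. Because the tether must be exo, the C8a methyl is endo and therefore trans to the ether bridge on C3a, which is the trans ring fusion of the target with oxygen in the place of H-3a, while C3a and C7 are fixed by the bridge. The step needs attack on one face of the ylide, and the quaternary C3 should secure it through allylic 1,3-strain (isopropyl next to the ring oxygen, the smaller silyloxy group next to the C4 oxide), reinforced by C1, which keeps its hydrogen on the face of the isopropyl group. Regiochemistry is fixed by the tether, high dilution disfavours dimerisation of the ylide, and the silyl ether prevents trapping of the ylide by the tertiary hydroxyl.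

Step 11
Reactants: 21 cycloadduct
Product: 23 (1R,3R,3aR,8aR)-6,8a-dimethyl-4-oxo-3-(propan-2-yl)-3-(triethylsilyloxy)-1,2,3,3a,4,5,8,8a-octahydroazulen-1-yl (2Z)-2-methylbut-2-enoate, via 3a-hydroxy ketone 22 (not isolated)
Conditions: SmI2 (5 equiv), THF/MeOH (10:1), −78 → −20 °C
Reagents that add atoms: none
Why: SmI2 reductive cleavage: two-electron reduction of the enone expels the allylic C7–O bond (vinylogous α-alkoxy ketone cleavage) and α-protonation of the dienolate leaves the alkene at C6=C7, the α-oxygenated ketone 22 is then deoxygenated at C3a, and the enolate should be protonated on the α-face, from which the oxygen departs and which is not shielded by the C3 silyloxy group, the C1 ester and the angular methyl, to give the trans ring fusion, while the trisubstituted enoate is not reduced at this temperature without HMPA.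

Step 12
Reactants: 23 silyloxy ketone
Product: 24 (1R,3R,3aR,8aR)-3-hydroxy-6,8a-dimethyl-4-oxo-3-(propan-2-yl)-1,2,3,3a,4,5,8,8a-octahydroazulen-1-yl (2Z)-2-methylbut-2-enoate
Conditions: HF·pyridine, pyridine, THF, 0 °C → rt
Reagents that add atoms: none
Why: Fluoride cleaves the Si–O bond under buffered non-basic conditions, which avoids retro-aldol opening of the β-hydroxy ketone and migration of the β,γ-alkene into conjugation.

Step 13
Reactants: 24 β-hydroxy ketone
Product: 25 (1R,3R,3aS,4S,8aR)-3,4-dihydroxy-6,8a-dimethyl-3-(propan-2-yl)-1,2,3,3a,4,5,8,8a-octahydroazulen-1-yl (2Z)-2-methylbut-2-enoate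
Conditions: Me4NBH(OAc)3, MeCN/AcOH (1:1), −30 °C
Reagents that add atoms: none
Why: Evans–Saksena reduction: the C3 hydroxyl binds the borohydride and delivers hydride intramolecularly to the β-face of the C4 carbonyl through a chair transition state, which gives the anti 1,3-diol with the new hydroxyl α (4S), cis to the hydrogen on C3a.

Step 14
Reactants: 25 diol; 26 4-methoxybenzoyl chloride
Product: 27 target CNP0204191.1
Conditions: 26, DMAP (cat.), pyridine, CH2Cl2, 0 °C → rt
Reagents that add atoms: none
Why: DMAP-catalysed acylation (nucleophilic catalysis) esterifies the only secondary hydroxyl, the tertiary C3 hydroxyl being too hindered to react, and completes the target.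

**Compound list**

1 | (2R)-2-hydroxy-3-methylbutanoic acid | CC(C)[C@@H](O)C(=O)O | starting material
2 | 2,2-dimethylpropanal (pivalaldehyde) | CC(C)(C)C=O | starting material
3 | (2R,5R)-2-tert-butyl-5-(propan-2-yl)-1,3-dioxolan-4-one (cis) | CC(C)[C@H]1O[C@@H](C(C)(C)C)OC1=O | intermediate
4 | 1-bromo-3-methylbut-2-ene (prenyl bromide) | CC(C)=CCBr | starting material
5 | lithium enolate of 3 (formed in the flask) | CC(C)C1=C(O[Li])O[C@H](C(C)(C)C)O1 | intermediate
6 | (2R,5R)-2-tert-butyl-5-(3-methylbut-2-en-1-yl)-5-(propan-2-yl)-1,3-dioxolan-4-one | CC(C)[C@@]1(CC=C(C)C)O[C@@H](C(C)(C)C)OC1=O | intermediate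
7 | (2R,5R)-2-tert-butyl-5-{[(2R)-3,3-dimethyloxiran-2-yl]methyl}-5-(propan-2-yl)-1,3-dioxolan-4-one | CC(C)[C@@]1(C[C@H]2OC2(C)C)O[C@@H](C(C)(C)C)OC1=O | intermediate
8 | (2R,5R)-2-tert-butyl-5-[(2R)-2-hydroxy-3-methylbut-3-en-1-yl]-5-(propan-2-yl)-1,3-dioxolan-4-one (formed in the flask) | CC(C)[C@@]1(C[C@@H](O)C(C)=C)O[C@@H](C(C)(C)C)OC1=O | intermediate
9 | (3R,5R)-3-hydroxy-3-(propan-2-yl)-5-(prop-1-en-2-yl)oxolan-2-one (isopropenyl cis to isopropyl) | CC(=C)[C@H]1C[C@@](O)(C(C)C)C(=O)O1 | intermediate
10 | (3R,5R)-3-(propan-2-yl)-5-(prop-1-en-2-yl)-3-(triethylsilyloxy)oxolan-2-one | CC(=C)[C@H]1C[C@@](O[Si](CC)(CC)CC)(C(C)C)C(=O)O1 | intermediate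
11 | 3-methylfuran | Cc1ccoc1 | starting material
12 | (4-methylfuran-2-yl)lithium (formed in the flask) | [Li]c1cc(C)co1 | intermediate
13 | (2R,4R)-4-hydroxy-5-methyl-1-(4-methylfuran-2-yl)-2-(propan-2-yl)-2-(triethylsilyloxy)hex-5-en-1-one | O[C@H](C[C@@](O[Si](CC)(CC)CC)(C(C)C)C(=O)c1cc(C)co1)C(C)=C | intermediate
14 | (2Z)-2-methylbut-2-enoic acid (angelic acid) | C/C=C(/C)C(=O)O | starting material
15 | (2Z)-2-methylbut-2-enoic 2,4,6-trichlorobenzoic anhydride (formed in the flask) | C/C=C(/C)C(=O)OC(=O)c1c(Cl)cc(Cl)cc1Cl | intermediate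
16 | (3R,5R)-2,6-dimethyl-5-(4-methylfuran-2-carbonyl)-5-(triethylsilyloxy)hept-1-en-3-yl (2Z)-2-methylbut-2-enoate | C/C=C(/C)C(=O)O[C@H](C[C@@](O[Si](CC)(CC)CC)(C(C)C)C(=O)c1cc(C)co1)C(C)=C | intermediate
17 | (3R,5R)-5-[hydroxy(4-methylfuran-2-yl)methyl]-2,6-dimethyl-5-(triethylsilyloxy)hept-1-en-3-yl (2Z)-2-methylbut-2-enoate, both carbinol epimers | C/C=C(/C)C(=O)O[C@H](C[C@@](O[Si](CC)(CC)CC)(C(C)C)C(O)c1cc(C)co1)C(C)=C | intermediate
18 | (3R,5R)-5-(6-hydroxy-5-methyl-3-oxo-3,6-dihydro-2H-pyran-2-yl)-2,6-dimethyl-5-(triethylsilyloxy)hept-1-en-3-yl (2Z)-2-methylbut-2-enoate, epimers at pyran C2 and C6 | C/C=C(/C)C(=O)O[C@H](C[C@@](O[Si](CC)(CC)CC)(C(C)C)C1OC(O)C(C)=CC1=O)C(C)=C | intermediate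
19 | 6-O-methanesulfonate of 18 (formed in the flask) | C/C=C(/C)C(=O)O[C@H](C[C@@](O[Si](CC)(CC)CC)(C(C)C)C1OC(OS(C)(=O)=O)C(C)=CC1=O)C(C)=C | intermediate
20 | 5-methyl-3-oxidopyrylium ylide carrying the side chain of 18 at C2 (formed in the flask) | C/C=C(/C)C(=O)O[C@H](C[C@@](O[Si](CC)(CC)CC)(C(C)C)c1[o+]cc(C)cc1[O-])C(C)=C | intermediate
21 | 3a,7-epoxy-6,8a-dimethyl-4-oxo-3-(propan-2-yl)-3-(triethylsilyloxy)-1,2,3,3a,4,7,8,8a-octahydroazulen-1-yl (2Z)-2-methylbut-2-enoate; C1, C3 and C8a as in the target, ether bridge α (trans to the C8a methyl), C5=C6 enone | C/C=C(/C)C(=O)O[C@@H]1C[C@@](O[Si](CC)(CC)CC)(C(C)C)[C@@]23O[C@@H](C[C@]21C)C(C)=CC3=O | intermediate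
22 | 3a-hydroxy-6,8a-dimethyl-4-oxo-3-(propan-2-yl)-3-(triethylsilyloxy)-1,2,3,3a,4,5,8,8a-octahydroazulen-1-yl (2Z)-2-methylbut-2-enoate; 3a-hydroxyl α (formed in the flask) | C/C=C(/C)C(=O)O[C@@H]1C[C@@](O[Si](CC)(CC)CC)(C(C)C)[C@]2(O)C(=O)CC(C)=CC[C@]21C | intermediate
23 | (1R,3R,3aR,8aR)-6,8a-dimethyl-4-oxo-3-(propan-2-yl)-3-(triethylsilyloxy)-1,2,3,3a,4,5,8,8a-octahydroazulen-1-yl (2Z)-2-methylbut-2-enoate (trans-fused) | C/C=C(/C)C(=O)O[C@@H]1C[C@@](O[Si](CC)(CC)CC)(C(C)C)[C@@H]2C(=O)CC(C)=CC[C@]21C | intermediate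
24 | (1R,3R,3aR,8aR)-3-hydroxy-6,8a-dimethyl-4-oxo-3-(propan-2-yl)-1,2,3,3a,4,5,8,8a-octahydroazulen-1-yl (2Z)-2-methylbut-2-enoate | C/C=C(/C)C(=O)O[C@@H]1C[C@@](O)(C(C)C)[C@@H]2C(=O)CC(C)=CC[C@]21C | intermediate
25 | (1R,3R,3aS,4S,8aR)-3,4-dihydroxy-6,8a-dimethyl-3-(propan-2-yl)-1,2,3,3a,4,5,8,8a-octahydroazulen-1-yl (2Z)-2-methylbut-2-enoate | C/C=C(/C)C(=O)O[C@@H]1C[C@@](O)(C(C)C)[C@@H]2[C@@H](O)CC(C)=CC[C@]21C | intermediate
26 | 4-methoxybenzoyl chloride | COc1ccc(cc1)C(Cl)=O | starting material
27 | (1R,3R,3aS,4S,8aR)-3-hydroxy-6,8a-dimethyl-1-{[(2Z)-2-methylbut-2-enoyl]oxy}-3-(propan-2-yl)-1,2,3,3a,4,5,8,8a-octahydroazulen-4-yl 4-methoxybenzoate (CNP0204191.1) | C/C=C(/C)C(=O)O[C@@H]1C[C@@](O)(C(C)C)[C@@H]2[C@@H](OC(=O)c3ccc(OC)cc3)CC(C)=CC[C@]21C | target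

**Totals.** Total step count: 14. Longest linear sequence: 14 steps (1 → 27).

**Steps most likely to fail.**

Step 11. The samarium enolate may be protonated on the β-face of C3a (cis ring fusion); a conformer with the isopropyl group pseudo-axial on the α-face would favour exactly that. The second C–O cleavage may also stall, or the enoate may be reduced by the excess reagent. The fallback sets out from 21 and comes back at 23. Conjugate reduction of the enone with [(Ph3P)CuH]6 (PhMe, rt, hydride on the open α-face) should give the saturated bridged ketone F1. SmI2 (2.2 equiv, THF/MeOH, −78 °C) then has only the α C–O bond of a simple α-alkoxy ketone to cleave, and the C7 alkoxide that stays on the α-face can pass the proton to C3a. The resulting 7-hydroxy ketone F2 can be equilibrated at C3a with DBU, because no alkene can migrate and the β-oxygen is silylated. Burgess dehydration (syn elimination with the cis hydrogen on C6) returns the route to 23.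

Step 10. The ylide may dimerise faster than it cyclises onto the hindered 1,1-disubstituted alkene, or the bulky conjugated allylic ester may erode the face selectivity or intercept the ylide. The fallback sets out from 13 and comes back at 21: the C1 hydroxyl is carried as an acetate and the angelate is put on the tricycle. Acetylation of 13 (Ac2O, DMAP, pyridine) gives the acetate ketone F3, NaBH4 reduction the furfuryl alcohol F4, and Achmatowicz rearrangement (NBS, NaHCO3, THF/H2O) the pyranone hemiacetal F5. MsCl and i-Pr2NEt in MeCN then lead, through the mesylate F6 and the ylide F7, to the tricyclic acetate F8. Methanolysis (K2CO3, MeOH, 0 °C) frees the C1 alcohol F9, and Yamaguchi esterification with 15 as in step 7 gives 21.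

Step 13. Ligand exchange at the hindered tertiary hydroxyl may be slow, so that hydride is not delivered intramolecularly and the wrong C4 epimer or no reduction results. The fallback sets out from 24 and comes back at 27. Syn-selective Narasaka–Prasad reduction (Et2BOMe, NaBH4, THF/MeOH, −78 °C, external hydride on the boron chelate) should give the C4-epimeric diol F10. Mitsunobu esterification with 4-methoxybenzoic acid (PPh3, DIAD, PhMe) then inverts C4 and gives the target 27 directly.

**Further compounds**

F1 | step 11 | 5,6-dihydro derivative of 21 (saturated bridged ketone, 6-methyl β) | C/C=C(/C)C(=O)O[C@@H]1C[C@@](O[Si](CC)(CC)CC)(C(C)C)[C@@]23O[C@@H](C[C@]21C)[C@@H](C)CC3=O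
F2 | step 11 | 7-hydroxy-6,8a-dimethyl-4-oxo-3-(propan-2-yl)-3-(triethylsilyloxy)decahydroazulen-1-yl (2Z)-2-methylbut-2-enoate (H-3a α, 7-hydroxyl α, 6-methyl β) | C/C=C(/C)C(=O)O[C@@H]1C[C@@](O[Si](CC)(CC)CC)(C(C)C)[C@@H]2C(=O)C[C@H](C)[C@@H](O)C[C@]21C
F3 | step 10 | (3R,5R)-2,6-dimethyl-5-(4-methylfuran-2-carbonyl)-5-(triethylsilyloxy)hept-1-en-3-yl acetate | CC(=O)O[C@H](C[C@@](O[Si](CC)(CC)CC)(C(C)C)C(=O)c1cc(C)co1)C(C)=C
F4 | step 10 | (3R,5R)-5-[hydroxy(4-methylfuran-2-yl)methyl]-2,6-dimethyl-5-(triethylsilyloxy)hept-1-en-3-yl acetate, both carbinol epimers | CC(=O)O[C@H](C[C@@](O[Si](CC)(CC)CC)(C(C)C)C(O)c1cc(C)co1)C(C)=C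
F5 | step 10 | (3R,5R)-5-(6-hydroxy-5-methyl-3-oxo-3,6-dihydro-2H-pyran-2-yl)-2,6-dimethyl-5-(triethylsilyloxy)hept-1-en-3-yl acetate | CC(=O)O[C@H](C[C@@](O[Si](CC)(CC)CC)(C(C)C)C1OC(O)C(C)=CC1=O)C(C)=C
F6 | step 10 | 6-O-methanesulfonate of F5 (formed in the flask) | CC(=O)O[C@H](C[C@@](O[Si](CC)(CC)CC)(C(C)C)C1OC(OS(C)(=O)=O)C(C)=CC1=O)C(C)=C
F7 | step 10 | 3-oxidopyrylium ylide of the acetate series (formed in the flask) | CC(=O)O[C@H](C[C@@](O[Si](CC)(CC)CC)(C(C)C)c1[o+]cc(C)cc1[O-])C(C)=C
F8 | step 10 | acetate analogue of 21 (tricyclic 3a,7-epoxy enone, C1 acetate) | CC(=O)O[C@@H]1C[C@@](O[Si](CC)(CC)CC)(C(C)C)[C@@]23O[C@@H](C[C@]21C)C(C)=CC3=O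
F9 | step 10 | C1 alcohol of the tricycle (21 without the angeloyl group) | O[C@@H]1C[C@@](O[Si](CC)(CC)CC)(C(C)C)[C@@]23O[C@@H](C[C@]21C)C(C)=CC3=O
F10 | step 13 | (1R,3R,3aS,4R,8aR)-3,4-dihydroxy-6,8a-dimethyl-3-(propan-2-yl)-1,2,3,3a,4,5,8,8a-octahydroazulen-1-yl (2Z)-2-methylbut-2-enoate (C4 epimer of 25) | C/C=C(/C)C(=O)O[C@@H]1C[C@@](O)(C(C)C)[C@@H]2[C@H](O)CC(C)=CC[C@]21C
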